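**Plan**

- Numbering: benzofuran O1, C2, C3, C3a–C7a; C9 is the hydroxymethyl carbon, C1′ the guaiacyl ipso carbon. The target is the trans-(2S,3R) isomer.
- Retrosynthesis: cut the aryl O–Si bond of a protected precursor, then O1–C2 and C3–C9 together, then C3–C3a (aryl–vinyl), then C2=C3 (methylenation of an aldehyde).
- Enabling feature: without O1–C2 and C9 the dihydrofuran is a flat 2-hydroxystilbene. Its C2 end is benzylic to the para-oxygenated guaiacyl ring (C1′) and carries positive charge well. Its C3 end is benzylic to ring A, which the C5 ester depletes, and the C7a hydroxyl sits in reach of C2 for a five-membered closure.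
- Forward: iodinate methyl vanillate; silylate and methylenate vanillin; join the two arenes by Heck coupling to the E-stilbene; add formaldehyde at C3 while the phenol closes the only new ring onto C2; remove the silyl group.
- Stereochemistry: no stereocentre exists before the key step. C3 comes from the chiral acid in the C–C bond formation, and C2 follows from C3 through trans-selective, reversible ring closure.

Key step: step 5

Assumption: the sense of induction of the confined acid cannot be predicted for this new substrate class; the catalyst enantiomer that delivers (3R) is to be chosen by trial.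

**Route**

Step 1
Reactants: 1 methyl vanillate (methyl 4-hydroxy-3-methoxybenzoate)
Product: 2 methyl 5-iodovanillate (methyl 4-hydroxy-3-iodo-5-methoxybenzoate)
Conditions: NIS (1.05 equiv), TFA (10 mol%), MeCN, 0 °C to rt
Reagents that add atoms: N-iodosuccinimide, O=C1CCC(=O)N1I
Why: Electrophilic aromatic iodination; the phenol directs to its only free ortho position because the para position carries the ester.

Step 2
Reactants: 3 vanillin (4-hydroxy-3-methoxybenzaldehyde)
Product: 4 O-TIPS-vanillin (3-methoxy-4-[(triisopropylsilyl)oxy]benzaldehyde)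
Conditions: TIPSCl (1.1 equiv), imidazole (2.2 equiv), DMF, rt
Reagents that add atoms: triisopropylsilyl chloride, CC(C)[Si](Cl)(C(C)C)C(C)C
Why: Imidazole-mediated silylation of the acidic phenol; the bulky silyl ether should survive ylide, Pd/amine and acid, resists silyl transfer from a quinoid cation, and keeps the para oxygen a strong donor.

Step 3
Reactants: 4 O-TIPS-vanillin
Product: 5 TIPS ether of 4-vinylguaiacol ((4-ethenyl-2-methoxyphenoxy)triisopropylsilane)
Conditions: Ph3PCH3Br (1.3 equiv), KOtBu (1.25 equiv), THF, 0 °C to rt
Reagents that add atoms: methyltriphenylphosphonium bromide, C[P+](c1ccccc1)(c1ccccc1)c1ccccc1.[Br-]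
Why: Wittig methylenation of an aromatic aldehyde with the non-stabilised ylide; the aryl silyl ether is inert to it.

Step 4
Reactants: 2 methyl 5-iodovanillate; 5 TIPS ether of 4-vinylguaiacol
Product: 6 methyl 4-hydroxy-3-methoxy-5-[(E)-2-{3-methoxy-4-[(triisopropylsilyl)oxy]phenyl}ethenyl]benzoate (E-2-hydroxystilbene)
Conditions: Pd(OAc)2 (5 mol%), P(o-tol)3 (10 mol%), Et3N (3 equiv), DMF, 90 °C
Reagents that add atoms: none
Why: Mizoroki–Heck coupling; oxidative addition into the ester-activated aryl iodide, syn-carbopalladation at the terminal carbon of the styrene and syn β-hydride elimination should give the E-stilbene, with the free phenol and the silyl ether tolerated under amine base.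

Step 5
Reactants: 6 E-2-hydroxystilbene; 7 formaldehyde (charged as paraformaldehyde)
Product: 8 curlignan TIPS ether (methyl (2S,3R)-3-(hydroxymethyl)-7-methoxy-2-{3-methoxy-4-[(triisopropylsilyl)oxy]phenyl}-2,3-dihydro-1-benzofuran-5-carboxylate)
Conditions: (CH2O)n (1.2 equiv as CH2O), the appropriate enantiomer of the confined imino-imidodiphosphate acid iIDP built from 3,3′-diaryl-BINOL units (5 mol%), CHCl3/cyclohexane, 0 °C; Et3N quench
Reagents that add atoms: none
Why: Proposed new method: the chiral acid cracks paraformaldehyde and holds monomeric formaldehyde as a hydrogen-bonded hydroxymethyl-cation equivalent; C3 of the stilbene attacks it (C3–C9) because the charge then develops at C2 as a para-silyloxybenzyl, quinoid oxocarbenium ion, while attack through C2 would place it beside ring A, whose phenol lone pair is engaged by the para ester, and the C7a phenol then collapses onto C2 (O1–C2). The closest known reaction type is the catalytic asymmetric intermolecular Prins reaction of styrenes with paraformaldehyde under confined imino-imidodiphosphate acids, where a second formaldehyde closes a 1,3-dioxane; here the internal phenol takes that role, and the reverse fragmentation of phenylcoumarans into stilbene and formaldehyde, familiar from lignin degradation, speaks for this open-cation manifold. The dihydrofuran ring closes 5-exo-trig, the phenol oxygen adding to C2 of the exocyclic quinoid C2=C1′ bond. C3 is set in the C–C bond-forming event by the chiral counter-anion, which is hydrogen-bonded to the phenol and leaves one face of the E-alkene open to the bound formaldehyde; C2 is set by C3, the aryl group settling anti to the new hydroxymethyl group, and since O1–C2 can re-ionise under the acid any cis isomer should drain to trans-(2S,3R) without touching C3. The step needs attack through C3, one alkene face, and capture by the phenol ahead of a proton or a second formaldehyde; the donor/acceptor bias of the two rings, the confined anion, the intramolecular five-membered closure and a near-stoichiometric formaldehyde charge at low temperature should secure them. The reaction is a pure addition, so every atom of 6 and 7 ends up in 8.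

Step 6
Reactants: 8 curlignan TIPS ether
Product: 9 curlignan (methyl (2S,3R)-2-(4-hydroxy-3-methoxyphenyl)-3-(hydroxymethyl)-7-methoxy-2,3-dihydro-1-benzofuran-5-carboxylate)
Conditions: TBAF (1.1 equiv), AcOH (1.2 equiv), THF, 0 °C
Reagents that add atoms: none
Why: Fluoride-mediated desilylation of an aryl silyl ether; acetic acid buffers the liberated phenoxide so that the base-labile O1–C2 benzylic aryl ether, the ester and both stereocentres should stay untouched.

**Compound list**

1 | methyl vanillate (methyl 4-hydroxy-3-methoxybenzoate) | COC(=O)c1ccc(O)c(OC)c1 | starting material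
2 | methyl 4-hydroxy-3-iodo-5-methoxybenzoate | COC(=O)c1cc(I)c(O)c(OC)c1 | intermediate
3 | vanillin (4-hydroxy-3-methoxybenzaldehyde) | COc1cc(C=O)ccc1O | starting material
4 | 3-methoxy-4-[(triisopropylsilyl)oxy]benzaldehyde | COc1cc(C=O)ccc1O[Si](C(C)C)(C(C)C)C(C)C | intermediate
5 | (4-ethenyl-2-methoxyphenoxy)triisopropylsilane | C=Cc1ccc(O[Si](C(C)C)(C(C)C)C(C)C)c(OC)c1 | intermediate
6 | methyl 4-hydroxy-3-methoxy-5-[(E)-2-{3-methoxy-4-[(triisopropylsilyl)oxy]phenyl}ethenyl]benzoate | COC(=O)c1cc(OC)c(O)c(/C=C/c2ccc(O[Si](C(C)C)(C(C)C)C(C)C)c(OC)c2)c1 | intermediate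
7 | formaldehyde (used as paraformaldehyde) | C=O | starting material
8 | methyl (2S,3R)-3-(hydroxymethyl)-7-methoxy-2-{3-methoxy-4-[(triisopropylsilyl)oxy]phenyl}-2,3-dihydro-1-benzofuran-5-carboxylate | COC(=O)c1cc(OC)c2c(c1)[C@H](CO)[C@@H](c1ccc(O[Si](C(C)C)(C(C)C)C(C)C)c(OC)c1)O2 | intermediate
9 | curlignan, methyl (2S,3R)-2-(4-hydroxy-3-methoxyphenyl)-3-(hydroxymethyl)-7-methoxy-2,3-dihydro-1-benzofuran-5-carboxylate | COC(=O)c1cc(OC)c2c(c1)[C@H](CO)[C@@H](c1ccc(O)c(OC)c1)O2 | target

**Step count**

Total: 6 steps. Longest linear sequence: 5 steps (3 → 4 → 5 → 6 → 8 → 9); the iodide 2 is made in one step and joins at step 4.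

**Steps most likely to fail**

Step 5 (new method). Several processes could defeat it:
- The acid may deliver a proton instead of formaldehyde to C3, closing the ring without C9.
- The ring-A phenol may polarise the alkene the other way, so that C2 attacks formaldehyde.
- A second formaldehyde may intercept the C2 cation before the phenol does.
- The bulky silyl stilbene may not fit the confined pocket, or the alkene face may be poorly discriminated.
- Reversible loss of formaldehyde may erode C3 on long exposure to acid.
- The electron-rich stilbene may dimerise by a cationic pathway.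

The fallback uses known chemistry, sets out from 2 and 4, and returns at 8. The phenol of 2 would be benzylated (BnBr, K2CO3, DMF) to methyl 4-(benzyloxy)-3-iodo-5-methoxybenzoate F1. Palladium-catalysed coupling with the Reformatsky reagent of tert-butyl bromoacetate (BrZnCH2CO2tBu, Pd2(dba)3/XPhos, THF) should give the tert-butyl arylacetate F2, which tolerates the methyl ester. TFA in CH2Cl2 would free the arylacetic acid F3. Acylation of (S)-4-benzyl-2-oxazolidinone through the pivaloyl mixed anhydride (PivCl, Et3N, LiCl, THF) should give the N-arylacetyl oxazolidinone F4. An Evans syn-aldol reaction (Bu2BOTf, iPr2NEt, CH2Cl2, −78 °C) with aldehyde 4 would fix the future C3 through the auxiliary and should give the (2S,3S)-syn-aldol imide F5. LiBH4 in THF/MeOH at 0 °C should cleave the imide reductively, sparing the aryl methyl ester, to the (1S,2R)-1,3-diol benzyl ether F6. Hydrogenolysis (H2, Pd/C, EtOAc) would free the phenol in the (1S,2R)-phenol diol F7. Catalytic acid (PPTS, CH2Cl2, 0 °C) should ionise the para-silyloxybenzylic alcohol, and the phenol would close the ring trans under thermodynamic control, giving 8 with C3 unchanged.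

Step 4 (Heck coupling). The ortho-iodophenoxide may tie up palladium and stall turnover, the electron-rich styrene may be arylated at its internal carbon or polymerise at 90 °C, and the silyl ether may be partly lost. The fallback replaces the Heck disconnection by a Suzuki coupling, sets out from 4 and 2, and returns at 6. Boron-Wittig olefination of 4 with lithiated bis(pinacolatoboryl)methane (CH2(Bpin)2, LiTMP, THF, −78 °C to rt) should give the (E)-alkenylboronate 2-[(E)-2-{3-methoxy-4-[(triisopropylsilyl)oxy]phenyl}ethenyl]-4,4,5,5-tetramethyl-1,3,2-dioxaborolane F8 without passing through the styrene. Suzuki–Miyaura coupling of F8 with 2 (Pd(dppf)Cl2, K3PO4, THF/H2O, 50 °C) should then give 6 with the E geometry retained.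

Step 6 (desilylation). Fluoride liberates a para-phenoxide that can expel the O1 aryloxide through a quinone methide; this would epimerise C2, open the ring or, in the extreme, release formaldehyde. The fallback changes the protecting group to one removed under neutral conditions, sets out from 3 and returns at 9. It reuses the step-5 protocol, which would already have been shown to work by the time step 6 becomes the problem. Benzylation of 3 (BnBr, K2CO3, DMF) would give 4-(benzyloxy)-3-methoxybenzaldehyde F9. Wittig methylenation as in step 3 should give 1-(benzyloxy)-4-ethenyl-2-methoxybenzene F10. Heck coupling with 2 as in step 4 should give the benzyl-protected E-stilbene F11. The step-5 protocol would give O-benzylcurlignan F12, with the benzyl ether as a planar donor at least equal to the silyl ether. Hydrogenolysis (H2, Pd/C, EtOAc, rt) should then release 9 without generating a phenoxide.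

**Further compounds**

F1 | step 5 | methyl 4-(benzyloxy)-3-iodo-5-methoxybenzoate | COC(=O)c1cc(I)c(OCc2ccccc2)c(OC)c1
F2 | step 5 | methyl 4-(benzyloxy)-3-(2-tert-butoxy-2-oxoethyl)-5-methoxybenzoate | COC(=O)c1cc(CC(=O)OC(C)(C)C)c(OCc2ccccc2)c(OC)c1
F3 | step 5 | 2-[2-(benzyloxy)-3-methoxy-5-(methoxycarbonyl)phenyl]acetic acid | COC(=O)c1cc(CC(=O)O)c(OCc2ccccc2)c(OC)c1
F4 | step 5 | methyl 4-(benzyloxy)-3-{2-[(4S)-4-benzyl-2-oxo-1,3-oxazolidin-3-yl]-2-oxoethyl}-5-methoxybenzoate | COC(=O)c1cc(CC(=O)N2[C@@H](Cc3ccccc3)COC2=O)c(OCc2ccccc2)c(OC)c1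
F5 | step 5 | methyl 4-(benzyloxy)-3-[(2S,3S)-1-[(4S)-4-benzyl-2-oxo-1,3-oxazolidin-3-yl]-3-hydroxy-3-{3-methoxy-4-[(triisopropylsilyl)oxy]phenyl}-1-oxopropan-2-yl]-5-methoxybenzoate | COC(=O)c1cc(OC)c(OCc2ccccc2)c(c1)[C@H](C(=O)N1[C@@H](Cc2ccccc2)COC1=O)[C@H](O)c1ccc(O[Si](C(C)C)(C(C)C)C(C)C)c(OC)c1
F6 | step 5 | methyl 4-(benzyloxy)-3-[(1S,2R)-1,3-dihydroxy-1-{3-methoxy-4-[(triisopropylsilyl)oxy]phenyl}propan-2-yl]-5-methoxybenzoate | COC(=O)c1cc(OC)c(OCc2ccccc2)c(c1)[C@H](CO)[C@H](O)c1ccc(O[Si](C(C)C)(C(C)C)C(C)C)c(OC)c1
F7 | step 5 | methyl 3-[(1S,2R)-1,3-dihydroxy-1-{3-methoxy-4-[(triisopropylsilyl)oxy]phenyl}propan-2-yl]-4-hydroxy-5-methoxybenzoate | COC(=O)c1cc(OC)c(O)c(c1)[C@H](CO)[C@H](O)c1ccc(O[Si](C(C)C)(C(C)C)C(C)C)c(OC)c1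
F8 | step 4 | 2-[(E)-2-{3-methoxy-4-[(triisopropylsilyl)oxy]phenyl}ethenyl]-4,4,5,5-tetramethyl-1,3,2-dioxaborolane | COc1cc(/C=C/B2OC(C)(C)C(C)(C)O2)ccc1O[Si](C(C)C)(C(C)C)C(C)C
F9 | step 6 | 4-(benzyloxy)-3-methoxybenzaldehyde | COc1cc(C=O)ccc1OCc1ccccc1
F10 | step 6 | 1-(benzyloxy)-4-ethenyl-2-methoxybenzene | C=Cc1ccc(OCc2ccccc2)c(OC)c1
F11 | step 6 | methyl 3-{(E)-2-[4-(benzyloxy)-3-methoxyphenyl]ethenyl}-4-hydroxy-5-methoxybenzoate | COC(=O)c1cc(OC)c(O)c(/C=C/c2ccc(OCc3ccccc3)c(OC)c2)c1
F12 | step 6 | methyl (2S,3R)-2-[4-(benzyloxy)-3-methoxyphenyl]-3-(hydroxymethyl)-7-methoxy-2,3-dihydro-1-benzofuran-5-carboxylate | COC(=O)c1cc(OC)c2c(c1)[C@H](CO)[C@@H](c1ccc(OCc3ccccc3)c(OC)c1)O2
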